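## Compound numbers used throughout

1 4-methoxybenzaldehyde; 2 N-acetylglycine; 3 azlactone; 4 arylpyruvic acid; 5 methyl arylpyruvate; 6 acyclic aldol adduct (not isolated); 7 hydroxybutenolide ester; 8 enol triflate; 9 deoxygenated butenolide ester; 10 butenolide acid; 11 C5 acetate; 12 bis(methyl ether) of the benzylidene butenolide; 13 diphenol; 14 rubrolide A.

Positions are given in butenolide numbering: O1, lactone carbonyl C2, C3, C4, C5, exocyclic C6.

## Analysis of the target

Rubrolide A (14) is a monocyclic γ-ylidene butenolide: a furan-2(5H)-one ring with a 3,5-dibromo-4-hydroxyphenyl group on C4, a 3,5-dibromo-4-hydroxybenzylidene group on C5 (exocyclic C6) and a hydrogen on C3. It has no stereogenic carbon. The only stereochemical element is the C5=C6 double bond, which is Z: the C6 aryl lies on the side of O1 and points away from the C4 aryl, so this is also the less crowded isomer and can be reached under equilibrating conditions. The sensitive groups are the cross-conjugated enol lactone (opened by strong nucleophiles, isomerized by light or acid), two acidic and oxidizable phenols, and four aryl bromides that would not survive zerovalent palladium, dissolving metals or organometallic reagents. The difficulty is therefore one of ordering and of alkene geometry, not of size. Two observations simplify it: all four bromines sit ortho to a phenolic hydroxyl whose para position is blocked, where electrophilic bromination goes by itself, and without them the two aryl groups are identical. The seventeen remaining carbons divide into a complete aryl-C3 unit (aryl–C4–C3–C2) and an aryl-C2 unit (aryl–C6–C5) that lacks only a carboxyl carbon on C5. Restoring that carboxyl at C5 and an oxygen at C3 turns the butenolide into the lactonized aldol dimer of an arylpyruvic ester, and the route rests on this hidden identity of the two halves.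

## Retrosynthetic reasoning

The four C–Br bonds of 14 are cut first, which leads to diphenol 13. Each bromine is ortho to a hydroxyl on a para-blocked ring, so the forward reaction is a plain fourfold electrophilic substitution. Doing it last keeps the aryl bromides away from the palladium step and from every base and oxidant used earlier. The forward step only has to spare C3 and the C5=C6 bond, both of which belong to an electron-poor enol lactone.

The two phenols of 13 are masked as the methyl ethers of 12. These ethers cost no step because they are already present in aldehyde 1. They tolerate the aqueous acid, the amidine base, the sulfonylation, the palladium-catalysed reduction, the saponification and the tetravalent lead oxidant of the later steps, the last of which would destroy a free phenol. One Lewis-acid ether cleavage removes both at the end.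

The C5=C6 bond of 12 is traced back to the C5 acetate 11 and from there to carboxylic acid 10. Retrosynthetically, a carboxyl carbon is attached to C5 and two hydrogens are returned to C6, which restores the missing carbon of the second aryl-C3 unit. In the forward direction an oxidative decarboxylation replaces the carboxyl by an acetoxy group on a carbon that already carries the ring oxygen. Loss of the acetoxy group with a C6 proton then gives the alkene. Only C6 carries hydrogens next to C5, so the position of the double bond is fixed and only its geometry has to settle, under acid, to the Z form.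

Acid 10 comes from methyl ester 9 by saponification. The C3–H bond of 9 is exchanged for a C3–O bond, which gives enol triflate 8 and, behind it, enol 7. The C3 oxygen is the former ketone of one pyruvate unit. It is not wanted in 14, but as an enol it is the one hydroxyl that can be sulfonylated and then replaced by hydrogen with palladium, and this happens before any bromine is present.

Hydroxybutenolide 7 is cut at O1–C2 and at C4–C5. Opening the lactone gives the acyclic aldol 6, and retro-aldol cleavage of C4–C5 divides 6 into two molecules of keto ester 5. No other pair of cuts in the ring gives two identical pieces: a cut at C3–C4 or at C5–C6 needs two different aryl building blocks and a separate way to fix the oxidation level of C5. The forward reaction must join the benzylic carbon of one molecule of 5 to the ketone carbon of another and then close the ring by acyl substitution at the ester of the donor half.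

Keto ester 5 is the methyl ester of arylpyruvic acid 4, and 4 is the hydrolysis product of azlactone 3. Azlactone 3 is cut at its exocyclic C=C bond into aldehyde 1 and N-acetylglycine 2. In the finished skeleton the aldehyde carbon becomes C4 in one half and C6 in the other. The glycine carbons become C3 and C2 in one half, and C5 plus the carboxyl that is later lost in the other.

## Alternatives that were turned down

Alternative 1: The ring is cut at O1–C2 and at C3=C4. C2 and C3 come from (triphenylphosphoranylidene)ketene A3, and everything else comes from the enol form of a 1,3-diaryl-1,2-dione, (Z)-1,3-bis(3,5-dibromo-4-methoxyphenyl)-2-hydroxyprop-2-en-1-one A2. In the key step the enol hydroxyl of A2 adds to A3 to give an ester-stabilized ylide. This ylide closes onto the neighbouring aryl ketone by an intramolecular Wittig reaction and gives (Z)-5-(3,5-dibromo-4-methoxybenzylidene)-4-(3,5-dibromo-4-methoxyphenyl)furan-2(5H)-one A1.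
- For it: the bromines are carried from the start, so no palladium step and no late bromination are needed. C3–H is formed directly, the Z geometry is inherited from the hydrogen-bonded enol of A2, and only one ether cleavage separates A1 from 14.
- Against it: A2 must be built from two different brominated aryl carbonyl components through a chalcone and an oxidative rearrangement, and it is a tautomerically mobile 1,2-dicarbonyl compound. The ylide formed from A3 is stabilized and has to attack a conjugated aryl ketone, so the closure should need heat. Under heat the O-acylated enol can lose its geometry or transfer its acyl group. A3 is moisture-sensitive and has to be prepared.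
- Comparison: Alternative 1 is shorter after ring formation and avoids the bromination selectivity question, and on these points it is the stronger plan. The chosen strategy offers instead two identical halves from one cheap aldehyde, a ring closure driven by an irreversible lactonization, and no dependence on the Wittig reactivity of a deactivated ketone.

Alternative 2: The skeleton is cut at C2–C3 and C4–C5 into 4-ethynylanisole A5, carbon dioxide A7 and the alkynylzinc reagent bromo[(4-methoxyphenyl)ethynyl]zinc A6. In the key step A5 and A7 couple on Ni(cod)2 with DBU to an oxanickelacyclopentenone in which nickel is bound to the aryl-bearing carbon. A6 then transmetalates, and reductive elimination should give the enynoic acid A4, which is (Z)-3,5-bis(4-methoxyphenyl)pent-2-en-4-ynoic acid. The carboxyl and alkynyl groups of A4 are cis, so a 5-exo-dig lactonization of A4 would lead to bis(methyl ether) 12 of the chosen route.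
- For it: this is by far the shortest path to 12. One step takes A5 to A4 and one more takes A4 to 12, against nine steps from 1. The syn relationship of carboxyl and alkyne in A4 comes from the metallacycle, and the geometry of C5=C6 follows from anti addition across the alkyne.
- Against it: the nickel complex is needed in stoichiometric amount and is air-sensitive. A terminal arylalkyne such as A5 can oligomerize on zerovalent nickel. Transfer of an sp carbon from A6 to the nickelacycle and its reductive elimination are the least secure variant of this coupling. The lactonization of A4 has to choose 5-exo over 6-endo closure, which would give a pyranone.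
- Comparison: Alternative 2 wins clearly on step count. The chosen strategy trades length for reactions that run with catalytic or cheap reagents on any scale and for a ring closure with no regiochemical choice.

Alternative 3: The butenolide is traced back to a four-membered ring, 4-hydroxy-4-(4-methoxybenzyl)-3-(4-methoxyphenyl)cyclobut-2-en-1-one A9. In the key step Pb(OAc)4 oxidizes the tertiary cyclobutenol of A9, and the bond between the carbinol carbon and the carbonyl carbon breaks. The former hydroxyl oxygen then closes onto the acyl carbon, and acetate is taken up at C5 to give 5-acetoxy-5-(4-methoxybenzyl)-4-(4-methoxyphenyl)furan-2(5H)-one A8. A8 is the same compound as acetate 11, so from there the two plans are identical.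
- For it: it is convergent and modular. The two aryl groups could differ, C3–H is present from the start, and neither a deoxygenation nor an ester hydrolysis is needed. It should reach 11 in fewer steps than the chosen route.
- Against it: A9 requires an arylcyclobutenedione, which has to be made from a squarate-type precursor or by a cycloaddition sequence, and a benzylic organometallic reagent that must select one of two carbonyl groups. The strained precursors are costly, and the same lead oxidant is still needed.
- Comparison: Alternative 3 is equal or better in step count up to 11. The chosen strategy reaches the same acetate from two commodity chemicals, with no regiochemical decision and with every skeletal carbon drawn from one monomer.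

Key step: step 4

## Route

Remark on the chemistry: compounds 6 to 11 are racemic. Their stereocentre at C5 becomes trigonal in step 9, so no enantiocontrol is planned. Compounds 7 to 10 are named on the 2,5-dihydrofuran-2-carboxylate parent, on which butenolide C3 is position 4 and butenolide C4 is position 3.

Step 1
Reactants: 1 4-methoxybenzaldehyde; 2 N-acetylglycine
Product: 3 (Z)-4-(4-methoxybenzylidene)-2-methyloxazol-5(4H)-one
Conditions: Ac2O, NaOAc, 100 °C
Reagents that add atoms: none
Why: Erlenmeyer–Plöchl azlactone synthesis: 2 is cyclodehydrated to the oxazolone, whose acidic C4–H condenses with the aldehyde; the Z alkene is the thermodynamic one and is of no consequence because it is destroyed in step 2.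

Step 2
Reactants: 3 (Z)-4-(4-methoxybenzylidene)-2-methyloxazol-5(4H)-one
Product: 4 3-(4-methoxyphenyl)-2-oxopropanoic acid
Conditions: 3 M aq. HCl, reflux
Reagents that add atoms: water, O
Why: Acid hydrolysis of the azlactone opens the ring, cleaves the acetamide and hydrolyses the resulting enamine to the ketone; the aryl methyl ether is stable to aqueous HCl, and 4 should crystallize on cooling and be used without long storage.

Step 3
Reactants: 4 3-(4-methoxyphenyl)-2-oxopropanoic acid
Product: 5 methyl 3-(4-methoxyphenyl)-2-oxopropanoate
Conditions: MeOH, H2SO4 (cat.), 40 °C
Reagents that add atoms: methanol, CO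
Why: Fischer esterification of an activated α-keto acid; acidic conditions are chosen so that no enolate of 5 is formed before the dimerization is wanted.

Step 4
Reactants: 5 methyl 3-(4-methoxyphenyl)-2-oxopropanoate (two molecules)
Product: 7 methyl 4-hydroxy-2-(4-methoxybenzyl)-3-(4-methoxyphenyl)-5-oxo-2,5-dihydrofuran-2-carboxylate (racemic), via acyclic aldol adduct 6 (not isolated)
Conditions: DBU (0.6 equiv), MeCN, 0 °C to rt, N2; then 1 M HCl
Reagents that add atoms: none
Why: DBU removes a benzylic proton of 5, which is acidified by the adjacent ketone and the aryl ring, and the enolate carbon adds to the ketone carbonyl of a second molecule of 5, forming C4–C5 and the tertiary alkoxide of 6. That alkoxide attacks the ester carbonyl of the donor half in a 5-exo-trig acyl substitution that expels methoxide and forms O1–C2; the geminal ester of the acceptor half cannot compete because it would give a three-membered ring. The resulting 3-oxolactone enolizes toward C4 and the acidic enol is deprotonated by DBU, which makes the otherwise reversible aldol addition irreversible. The closest known reaction type is the base-mediated self-condensation of pyruvic and arylpyruvic esters to 4-aryl-5-benzyl-3-hydroxybutenolide-5-carboxylates. The one lasting stereocentre, quaternary C5, is formed without a controlling element, so 7 is racemic, which does not matter because C5 becomes trigonal in step 9; the second stereocentre of 6 at C4 disappears on enolization. The step needs carbon attack at the ketone and not at an ester, and a single site of enolization: the ketone of an α-keto ester is the most electrophilic carbonyl present, 5 has only one enolizable position, and one monomer in both roles leaves no cross-coupling problem. Further aldol chemistry of the product is blocked because the nucleophilic carbon of its enolate, C4, is fully substituted.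

Step 5
Reactants: 7 methyl 4-hydroxy-2-(4-methoxybenzyl)-3-(4-methoxyphenyl)-5-oxo-2,5-dihydrofuran-2-carboxylate
Product: 8 methyl 2-(4-methoxybenzyl)-3-(4-methoxyphenyl)-5-oxo-4-(trifluoromethylsulfonyloxy)-2,5-dihydrofuran-2-carboxylate (racemic)
Conditions: Tf2O, pyridine, CH2Cl2, −78 to 0 °C
Reagents that add atoms: trifluoromethanesulfonic anhydride, O=S(=O)(OS(=O)(=O)C(F)(F)F)C(F)(F)F
Why: O-Sulfonylation of an acidic enol, the only hydroxyl in the molecule, gives the enol triflate; the carbon end of the enolate (C4) is fully substituted and hindered, so the reaction takes place at oxygen.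

Step 6
Reactants: 8 methyl 2-(4-methoxybenzyl)-3-(4-methoxyphenyl)-5-oxo-4-(trifluoromethylsulfonyloxy)-2,5-dihydrofuran-2-carboxylate
Product: 9 methyl 2-(4-methoxybenzyl)-3-(4-methoxyphenyl)-5-oxo-2,5-dihydrofuran-2-carboxylate (racemic)
Conditions: Pd(OAc)2 (5 mol %), PPh3 (10 mol %), HCO2H, Et3N, DMF, 60 °C
Reagents that add atoms: none
Why: Palladium-catalysed formate reduction of an enol triflate: zerovalent palladium inserts into the C3–O bond of the electron-poor triflate, formate exchanges for triflate and loses CO2 to give a palladium hydride, and reductive elimination forms C3–H; esters, lactone and aryl ethers are inert, and no aryl halide is yet present.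

Step 7
Reactants: 9 methyl 2-(4-methoxybenzyl)-3-(4-methoxyphenyl)-5-oxo-2,5-dihydrofuran-2-carboxylate
Product: 10 2-(4-methoxybenzyl)-3-(4-methoxyphenyl)-5-oxo-2,5-dihydrofuran-2-carboxylic acid (racemic)
Conditions: LiOH (3 equiv), THF/H2O, 0 °C; then 1 M HCl, 0 °C, used at once
Reagents that add atoms: lithium hydroxide, [Li+].[OH-]
Why: Saponification of a methyl ester activated by the α-acyloxy oxygen; hydroxide may also open the lactone, but the resulting Z-configured γ-hydroxy enoic acid can only reclose to the same butenolide on acidification, and no position in 9 can epimerize or eliminate.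

Step 8
Reactants: 10 2-(4-methoxybenzyl)-3-(4-methoxyphenyl)-5-oxo-2,5-dihydrofuran-2-carboxylic acid
Product: 11 5-acetoxy-5-(4-methoxybenzyl)-4-(4-methoxyphenyl)furan-2(5H)-one (racemic)
Conditions: Pb(OAc)4 (1.3 equiv), pyridine, benzene, 60 °C
Reagents that add atoms: lead tetraacetate, CC(=O)O[Pb](OC(C)=O)(OC(C)=O)OC(C)=O
Why: Oxidative decarboxylation with Pb(OAc)4: the lead carboxylate loses CO2 to a C5 radical stabilized by O1 and the ring alkene, this is oxidized to the oxygen-stabilized cation, and acetate is taken up at C5; the reaction type is established for carboxylic acids whose α-carbon carries an oxygen or acylamino substituent, and the phenols are still protected.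

Step 9
Reactants: 11 5-acetoxy-5-(4-methoxybenzyl)-4-(4-methoxyphenyl)furan-2(5H)-one
Product: 12 (Z)-5-(4-methoxybenzylidene)-4-(4-methoxyphenyl)furan-2(5H)-one
Conditions: TsOH·H2O (10 mol %), toluene, 90 °C
Reagents that add atoms: none
Why: Acid-catalysed E1 elimination, the known deacyloxylation or dehydration of 5-acyloxy- and 5-hydroxy-5-benzylbutenolides to 5-benzylidenebutenolides: the tertiary acetoxy group ionizes to the O1-stabilized cation and a C6 proton, the only β-hydrogen available, is lost. Reversible protonation lets the new alkene settle in the Z geometry, in which the C6 aryl avoids the C4 aryl.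

Step 10
Reactants: 12 (Z)-5-(4-methoxybenzylidene)-4-(4-methoxyphenyl)furan-2(5H)-one
Product: 13 (Z)-5-(4-hydroxybenzylidene)-4-(4-hydroxyphenyl)furan-2(5H)-one
Conditions: BBr3 (5 equiv), CH2Cl2, −78 °C to rt; then H2O
Reagents that add atoms: none
Why: Lewis-acid cleavage of both aryl methyl ethers through the aryloxyboron bromides with bromide attack at the methyl groups; the lactone and the conjugated alkenes are not attacked, and the Z geometry is the thermodynamic one and is kept.

Step 11
Reactants: 13 (Z)-5-(4-hydroxybenzylidene)-4-(4-hydroxyphenyl)furan-2(5H)-one
Product: 14 rubrolide A, (Z)-5-(3,5-dibromo-4-hydroxybenzylidene)-4-(3,5-dibromo-4-hydroxyphenyl)furan-2(5H)-one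
Conditions: Br2 (4.1 equiv), KBr, dioxane/H2O, rt
Reagents that add atoms: bromine, BrBr
Why: Electrophilic aromatic bromination: each para-substituted phenol directs two bromines to its free ortho positions, which are much more reactive than C3 or the C5=C6 bond of the carbonyl-conjugated enol lactone; limiting bromine to four equivalents should stop the reaction at the tetrabromide.

## Compound list

1 | 4-methoxybenzaldehyde | COc1ccc(C=O)cc1 | starting material
2 | N-acetylglycine | CC(=O)NCC(=O)O | starting material
3 | (Z)-4-(4-methoxybenzylidene)-2-methyloxazol-5(4H)-one | CC1=N/C(=C\c2ccc(OC)cc2)C(=O)O1 | intermediate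
4 | 3-(4-methoxyphenyl)-2-oxopropanoic acid | COc1ccc(CC(=O)C(=O)O)cc1 | intermediate
5 | methyl 3-(4-methoxyphenyl)-2-oxopropanoate | COC(=O)C(=O)Cc1ccc(OC)cc1 | intermediate
6 | dimethyl 2-hydroxy-2-(4-methoxybenzyl)-3-(4-methoxyphenyl)-4-oxopentanedioate (racemic, mixture of diastereomers) | COC(=O)C(O)(Cc1ccc(OC)cc1)C(c1ccc(OC)cc1)C(=O)C(=O)OC | intermediate (not isolated)
7 | methyl 4-hydroxy-2-(4-methoxybenzyl)-3-(4-methoxyphenyl)-5-oxo-2,5-dihydrofuran-2-carboxylate (racemic) | COC(=O)C1(Cc2ccc(OC)cc2)OC(=O)C(O)=C1c1ccc(OC)cc1 | intermediate
8 | methyl 2-(4-methoxybenzyl)-3-(4-methoxyphenyl)-5-oxo-4-(trifluoromethylsulfonyloxy)-2,5-dihydrofuran-2-carboxylate (racemic) | COC(=O)C1(Cc2ccc(OC)cc2)OC(=O)C(OS(=O)(=O)C(F)(F)F)=C1c1ccc(OC)cc1 | intermediate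
9 | methyl 2-(4-methoxybenzyl)-3-(4-methoxyphenyl)-5-oxo-2,5-dihydrofuran-2-carboxylate (racemic) | COC(=O)C1(Cc2ccc(OC)cc2)OC(=O)C=C1c1ccc(OC)cc1 | intermediate
10 | 2-(4-methoxybenzyl)-3-(4-methoxyphenyl)-5-oxo-2,5-dihydrofuran-2-carboxylic acid (racemic) | OC(=O)C1(Cc2ccc(OC)cc2)OC(=O)C=C1c1ccc(OC)cc1 | intermediate
11 | 5-acetoxy-5-(4-methoxybenzyl)-4-(4-methoxyphenyl)furan-2(5H)-one (racemic) | CC(=O)OC1(Cc2ccc(OC)cc2)OC(=O)C=C1c1ccc(OC)cc1 | intermediate
12 | (Z)-5-(4-methoxybenzylidene)-4-(4-methoxyphenyl)furan-2(5H)-one | O=C1C=C(c2ccc(OC)cc2)/C(=C/c2ccc(OC)cc2)O1 | intermediate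
13 | (Z)-5-(4-hydroxybenzylidene)-4-(4-hydroxyphenyl)furan-2(5H)-one | O=C1C=C(c2ccc(O)cc2)/C(=C/c2ccc(O)cc2)O1 | intermediate
14 | rubrolide A, (Z)-5-(3,5-dibromo-4-hydroxybenzylidene)-4-(3,5-dibromo-4-hydroxyphenyl)furan-2(5H)-one | O=C1C=C(c2cc(Br)c(O)c(Br)c2)/C(=C/c2cc(Br)c(O)c(Br)c2)O1 | target

## Step count and least certain steps

Total step count: 11. Longest linear sequence: 11 steps (1 to 14; the route is fully linear, with 2 entering in step 1).

Step 4 (key step).
- What may go wrong: the aldol addition can revert before the lactone closes, because 5 rests mainly as its conjugated enol and offers little of the keto form as acceptor. The electron-rich enolate can also be degraded by adventitious oxygen, with cleavage back to the aldehyde oxidation level.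
- Fallback: it sets out from 5 and returns at 7, and makes the two roles of the monomer explicit. Silylation of 5 (TMSCl, Et3N, CH2Cl2) should give the silyl enol ether methyl (Z)-3-(4-methoxyphenyl)-2-(trimethylsilyloxy)prop-2-enoate F1. A Mukaiyama aldol addition of F1 to a second equivalent of 5 (TiCl4, CH2Cl2, −78 °C) should give the aldol 6 under non-equilibrating conditions. Brief treatment with catalytic TsOH should then close the lactone to 7.

Step 6.
- What may go wrong: formate or amine can attack at sulfur and return enol 7. Oxidative addition at a fully substituted alkene next to a quaternary carbon can be slow. A palladium hydride can reduce the conjugated C3=C4 bond.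
- Fallback: it sets out from 7 and returns at 9, and avoids the triflate altogether. Condensation of the C3 ketone tautomer of 7 with tosylhydrazide (MeOH, cat. HCl) should give the tosylhydrazone methyl 2-(4-methoxybenzyl)-3-(4-methoxyphenyl)-5-oxo-4-(2-tosylhydrazinylidene)tetrahydrofuran-2-carboxylate F2. Bamford–Stevens elimination of sulfinate (DBU, CH2Cl2) should give the α-diazo lactone methyl 4-diazo-2-(4-methoxybenzyl)-3-(4-methoxyphenyl)-5-oxotetrahydrofuran-2-carboxylate F3. Rh2(OAc)4 (1 mol %, CH2Cl2, rt) should convert F3 into a carbenoid that takes the tertiary benzylic hydrogen from C4 by 1,2-hydride shift and so gives 9.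

Step 7.
- What may go wrong: the carboxylate can lose CO2 without oxidation during hydrolysis or acidification, because the C5 carbanion it leaves behind is an aromatic 2-oxidofuran. That gives material at the wrong oxidation level.
- Fallback: it sets out from 9 and returns at 12, and makes this decarboxylation the plan while supplying the oxidation separately. Krapcho dealkoxycarbonylation of 9 (LiCl, wet DMSO, 130 °C) should give 5-(4-methoxybenzyl)-4-(4-methoxyphenyl)furan-2(5H)-one F4. Silylation (TBSOTf, Et3N, CH2Cl2) should give the silyloxyfuran tert-butyl{[5-(4-methoxybenzyl)-4-(4-methoxyphenyl)furan-2-yl]oxy}dimethylsilane F5. Bromination at the γ-carbon (NBS, THF, −78 °C) should give 5-bromo-5-(4-methoxybenzyl)-4-(4-methoxyphenyl)furan-2(5H)-one F6. Dehydrobromination toward C6 (Et3N), with a short acid equilibration as in step 9 if needed, should give 12.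

Step 8.
- What may go wrong: the lead reagent can attack the electron-rich anisyl rings or their benzylic position electrophilically, and the C5 radical can be diverted before it is oxidized and captured by acetate.
- Fallback: it sets out from 10 and returns at 12, and uses a radical chain with no strong oxidant. Coupling of 10 with 2-mercaptopyridine N-oxide (DCC, CH2Cl2, dark) should give the thiohydroxamate ester 2-thioxopyridin-1(2H)-yl 2-(4-methoxybenzyl)-3-(4-methoxyphenyl)-5-oxo-2,5-dihydrofuran-2-carboxylate F7. Visible-light irradiation should induce Barton decarboxylation with transfer of the pyridylthio group to C5 and give 5-(4-methoxybenzyl)-4-(4-methoxyphenyl)-5-(pyridin-2-ylsulfanyl)furan-2(5H)-one F8. Oxidation with mCPBA (CH2Cl2, −78 °C) should give the sulfoxide 5-(4-methoxybenzyl)-4-(4-methoxyphenyl)-5-(pyridin-2-ylsulfinyl)furan-2(5H)-one F9. Thermal syn-elimination of F9 toward C6 on warming should give 12, which would be equilibrated to the Z isomer with acid as in step 9.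

## Further compounds

F1 | step 4 | methyl (Z)-3-(4-methoxyphenyl)-2-(trimethylsilyloxy)prop-2-enoate | COC(=O)/C(O[Si](C)(C)C)=C/c1ccc(OC)cc1
F2 | step 6 | methyl 2-(4-methoxybenzyl)-3-(4-methoxyphenyl)-5-oxo-4-(2-tosylhydrazinylidene)tetrahydrofuran-2-carboxylate (racemic, mixture of diastereomers) | COC(=O)C1(Cc2ccc(OC)cc2)OC(=O)C(=NNS(=O)(=O)c2ccc(C)cc2)C1c1ccc(OC)cc1
F3 | step 6 | methyl 4-diazo-2-(4-methoxybenzyl)-3-(4-methoxyphenyl)-5-oxotetrahydrofuran-2-carboxylate (racemic, mixture of diastereomers) | COC(=O)C1(Cc2ccc(OC)cc2)OC(=O)C(=[N+]=[N-])C1c1ccc(OC)cc1
F4 | step 7 | 5-(4-methoxybenzyl)-4-(4-methoxyphenyl)furan-2(5H)-one (racemic) | O=C1C=C(c2ccc(OC)cc2)C(Cc2ccc(OC)cc2)O1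
F5 | step 7 | tert-butyl{[5-(4-methoxybenzyl)-4-(4-methoxyphenyl)furan-2-yl]oxy}dimethylsilane | CC(C)(C)[Si](C)(C)Oc1cc(-c2ccc(OC)cc2)c(Cc2ccc(OC)cc2)o1
F6 | step 7 | 5-bromo-5-(4-methoxybenzyl)-4-(4-methoxyphenyl)furan-2(5H)-one (racemic) | O=C1C=C(c2ccc(OC)cc2)C(Br)(Cc2ccc(OC)cc2)O1
F7 | step 8 | 2-thioxopyridin-1(2H)-yl 2-(4-methoxybenzyl)-3-(4-methoxyphenyl)-5-oxo-2,5-dihydrofuran-2-carboxylate (racemic) | S=C1C=CC=CN1OC(=O)C1(Cc2ccc(OC)cc2)OC(=O)C=C1c1ccc(OC)cc1
F8 | step 8 | 5-(4-methoxybenzyl)-4-(4-methoxyphenyl)-5-(pyridin-2-ylsulfanyl)furan-2(5H)-one (racemic) | O=C1C=C(c2ccc(OC)cc2)C(Sc2ccccn2)(Cc2ccc(OC)cc2)O1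
F9 | step 8 | 5-(4-methoxybenzyl)-4-(4-methoxyphenyl)-5-(pyridin-2-ylsulfinyl)furan-2(5H)-one (mixture of diastereomers) | O=C1C=C(c2ccc(OC)cc2)C(S(=O)c2ccccn2)(Cc2ccc(OC)cc2)O1
A1 | alternative 1 | (Z)-5-(3,5-dibromo-4-methoxybenzylidene)-4-(3,5-dibromo-4-methoxyphenyl)furan-2(5H)-one | O=C1C=C(c2cc(Br)c(OC)c(Br)c2)/C(=C/c2cc(Br)c(OC)c(Br)c2)O1
A2 | alternative 1 | (Z)-1,3-bis(3,5-dibromo-4-methoxyphenyl)-2-hydroxyprop-2-en-1-one | O=C(c1cc(Br)c(OC)c(Br)c1)/C(O)=C/c1cc(Br)c(OC)c(Br)c1
A3 | alternative 1 | (triphenylphosphoranylidene)ketene | O=C=C=P(c1ccccc1)(c1ccccc1)c1ccccc1
A4 | alternative 2 | (Z)-3,5-bis(4-methoxyphenyl)pent-2-en-4-ynoic acid | OC(=O)/C=C(c1ccc(OC)cc1)\C#Cc1ccc(OC)cc1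
A5 | alternative 2 | 4-ethynylanisole | COc1ccc(C#C)cc1
A6 | alternative 2 | bromo[(4-methoxyphenyl)ethynyl]zinc | COc1ccc(C#C[Zn]Br)cc1
A7 | alternative 2 | carbon dioxide | O=C=O
A8 | alternative 3 | 5-acetoxy-5-(4-methoxybenzyl)-4-(4-methoxyphenyl)furan-2(5H)-one (racemic; identical with 11) | CC(=O)OC1(Cc2ccc(OC)cc2)OC(=O)C=C1c1ccc(OC)cc1
A9 | alternative 3 | 4-hydroxy-4-(4-methoxybenzyl)-3-(4-methoxyphenyl)cyclobut-2-en-1-one (racemic) | O=C1C=C(c2ccc(OC)cc2)C1(O)Cc1ccc(OC)cc1
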